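**Retrosynthetic overview**
1. Target 18 ⇐ 17 by one hydrogenation (C=C, aryl O‑benzyl, benzyl ester); 17 ⇐ 16 by desilylation.
2. 16 ⇐ aldehyde 14 plus a methallyl nucleophile: the benzylic C–C bond and the (S)‑carbinol are made together by reagent‑controlled asymmetric carbonyl methallylation.
3. 14 ⇐ phenol 7 (ring B) plus aryl fluoride 13 (ring A) by SNAr; the fluoride is para to CHO and ortho to the ester.
4. 7 ⇐ 5‑methyl‑o‑vanillin 1; 13 ⇐ 4‑fluoro‑2‑methoxybenzaldehyde 8 (carboxylation between F and OMe by directed metalation).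
5. No ring is formed: both benzene rings are bought. The ring B fragment is made first, ring A second, then they are joined.

Assumption: 1 and 8 are bought as catalogue chemicals; "(−)‑Ipc2BOMe" is the dIpc reagent derived from (+)‑α‑pinene.

**Step 1**
Reactants: 1 2-hydroxy-3-methoxy-5-methylbenzaldehyde
Product: 3 2,3-dihydroxy-5-methylbenzaldehyde, via cyclic bromoborate 2 (not isolated)
Conditions: BBr3, CH2Cl2, −78 °C → rt; then H2O
Reagents that add atoms: none
Why: Lewis‑acid ether cleavage (BBr3 demethylation) of the aryl methyl ether is standard for o‑vanillins, and the aldehyde survives.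

**Step 2**
Reactants: 3 2,3-dihydroxy-5-methylbenzaldehyde
Product: 5 3-(benzyloxy)-2-hydroxy-5-methylbenzaldehyde, via disodium catecholate 4 (not isolated)
Conditions: NaH (2.2 equiv), DMSO, rt; then BnBr (1.0 equiv), rt; 1 M HCl work‑up
Reagents that add atoms: benzyl bromide BrCc1ccccc1
Why: Williamson etherification of the dianion goes at O‑3, because that phenoxide is not stabilised by the ortho aldehyde and is much more nucleophilic than O‑2.

**Step 3**
Reactants: 5 3-(benzyloxy)-2-hydroxy-5-methylbenzaldehyde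
Product: 6 2-(benzyloxy)-6-(hydroxymethyl)-4-methylphenol
Conditions: NaBH4, MeOH/THF, 0 °C
Reagents that add atoms: none
Why: Borohydride reduction of the aryl aldehyde leaves the benzyl ether and phenol untouched.

**Step 4**
Reactants: 6 2-(benzyloxy)-6-(hydroxymethyl)-4-methylphenol
Product: 7 2-(benzyloxy)-6-({[tert-butyl(dimethyl)silyl]oxy}methyl)-4-methylphenol
Conditions: TBSCl (1.05 equiv), imidazole, DMF, 0 °C
Reagents that add atoms: tert-butyldimethylsilyl chloride CC(C)(C)[Si](C)(C)Cl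
Why: Silylation of the primary alcohol is much faster than that of the di‑ortho‑substituted phenol, as with salicyl alcohol itself.

**Step 5**
Reactants: 8 4-fluoro-2-methoxybenzaldehyde
Product: 9 2-(4-fluoro-2-methoxyphenyl)-1,3-dioxolane
Conditions: ethylene glycol, TsOH (cat.), toluene, reflux, Dean–Stark
Reagents that add atoms: ethylene glycol OCCO
Why: Acid‑catalysed acetalisation with azeotropic water removal masks the aldehyde against the organolithium of the next step.

**Step 6**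
Reactants: 9 2-(4-fluoro-2-methoxyphenyl)-1,3-dioxolane
Product: 12 6-fluoro-3-formyl-2-methoxybenzoic acid, via aryllithium 10 (not isolated), via lithium carboxylate 11 (not isolated)
Conditions: s‑BuLi, TMEDA, THF, −78 °C; CO2; then 2 M HCl, THF, rt
Reagents that add atoms: carbon dioxide O=C=O; water O
Why: Directed ortho‑metalation removes the most acidic proton, flanked by F and OMe (as in 3‑fluoroanisole and 4‑fluoroveratrole); the aryllithium is carboxylated and the acidic work‑up hydrolyses the dioxolane.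

**Step 7**
Reactants: 12 6-fluoro-3-formyl-2-methoxybenzoic acid
Product: 13 benzyl 6-fluoro-3-formyl-2-methoxybenzoate
Conditions: BnBr, K2CO3, DMF, rt
Reagents that add atoms: benzyl bromide BrCc1ccccc1
Why: SN2 O‑alkylation of the carboxylate esterifies the di‑ortho‑substituted acid without attack at its hindered carbonyl.

**Step 8**
Reactants: 7 2-(benzyloxy)-6-({[tert-butyl(dimethyl)silyl]oxy}methyl)-4-methylphenol; 13 benzyl 6-fluoro-3-formyl-2-methoxybenzoate
Product: 14 benzyl 6-[2-(benzyloxy)-6-({[tert-butyl(dimethyl)silyl]oxy}methyl)-4-methylphenoxy]-3-formyl-2-methoxybenzoate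
Conditions: K2CO3, DMF, 70 °C
Reagents that add atoms: none
Why: SNAr through a Meisenheimer adduct: the fluoride is para to CHO and ortho to the ester, and is a far better leaving group than the methoxy group.

**Step 9**
Reactants: 14 benzyl 6-[2-(benzyloxy)-6-({[tert-butyl(dimethyl)silyl]oxy}methyl)-4-methylphenoxy]-3-formyl-2-methoxybenzoate
Product: 16 benzyl 6-[2-(benzyloxy)-6-({[tert-butyl(dimethyl)silyl]oxy}methyl)-4-methylphenoxy]-3-[(1S)-1-hydroxy-3-methylbut-3-en-1-yl]-2-methoxybenzoate, via diisopinocampheylborinate 15 (not isolated)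
Conditions: (−)‑Ipc2BOMe, methallylMgCl, Et2O, −78 °C → rt; then 14, −78 °C; then 3 M NaOH, 30% H2O2, 0 °C → rt
Reagents that add atoms: methallylmagnesium chloride CC(=C)C[Mg]Cl
Why: Brown asymmetric allylboration (carbonyl methallylation) through a chair six‑membered transition state; the dIpc ligands deliver the methallyl group to the Si face of the aryl aldehyde and set the (S)‑carbinol, and the ester does not react with the allylborane.

**Step 10**
Reactants: 16 benzyl 6-[2-(benzyloxy)-6-({[tert-butyl(dimethyl)silyl]oxy}methyl)-4-methylphenoxy]-3-[(1S)-1-hydroxy-3-methylbut-3-en-1-yl]-2-methoxybenzoate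
Product: 17 benzyl 6-[2-(benzyloxy)-6-(hydroxymethyl)-4-methylphenoxy]-3-[(1S)-1-hydroxy-3-methylbut-3-en-1-yl]-2-methoxybenzoate
Conditions: TBAF, AcOH (1:1), THF, 0 °C → rt
Reagents that add atoms: none
Why: Fluoride‑driven desilylation; the acetic acid buffer prevents the liberated alkoxide from attacking the neighbouring ester (eight‑membered lactone).

**Step 11**
Reactants: 17 benzyl 6-[2-(benzyloxy)-6-(hydroxymethyl)-4-methylphenoxy]-3-[(1S)-1-hydroxy-3-methylbut-3-en-1-yl]-2-methoxybenzoate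
Product: 18 6-[2-hydroxy-6-(hydroxymethyl)-4-methylphenoxy]-3-[(1S)-1-hydroxy-3-methylbutyl]-2-methoxybenzoic acid
Conditions: H2 (1 atm), 10% Pd/C, EtOAc, rt, stopped at full conversion
Reagents that add atoms: none
Why: Catalytic hydrogenation saturates the 1,1‑disubstituted alkene and hydrogenolyses the aryl benzyl ether and benzyl ester; in neutral EtOAc the benzylic alcohols are cleaved far more slowly and the stereocentre is not touched.

**Compound list**
1 | 2-hydroxy-3-methoxy-5-methylbenzaldehyde (5‑methyl‑o‑vanillin) | Cc1cc(C=O)c(O)c(OC)c1 | starting material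
2 | 2-bromo-6-methyl-1,3,2-benzodioxaborole-4-carbaldehyde (cyclic bromoborate) | Cc1cc(C=O)c2OB(Br)Oc2c1 | intermediate (not isolated)
3 | 2,3-dihydroxy-5-methylbenzaldehyde | Cc1cc(C=O)c(O)c(O)c1 | intermediate
4 | disodium 3-formyl-5-methylbenzene-1,2-diolate | Cc1cc(C=O)c([O-])c([O-])c1.[Na+].[Na+] | intermediate (not isolated)
5 | 3-(benzyloxy)-2-hydroxy-5-methylbenzaldehyde | Cc1cc(C=O)c(O)c(OCc2ccccc2)c1 | intermediate
6 | 2-(benzyloxy)-6-(hydroxymethyl)-4-methylphenol | Cc1cc(CO)c(O)c(OCc2ccccc2)c1 | intermediate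
7 | 2-(benzyloxy)-6-({[tert-butyl(dimethyl)silyl]oxy}methyl)-4-methylphenol | Cc1cc(CO[Si](C)(C)C(C)(C)C)c(O)c(OCc2ccccc2)c1 | intermediate
8 | 4-fluoro-2-methoxybenzaldehyde | COc1cc(F)ccc1C=O | starting material
9 | 2-(4-fluoro-2-methoxyphenyl)-1,3-dioxolane | COc1cc(F)ccc1C1OCCO1 | intermediate
10 | [3-(1,3-dioxolan-2-yl)-6-fluoro-2-methoxyphenyl]lithium | COc1c([Li])c(F)ccc1C1OCCO1 | intermediate (not isolated)
11 | lithium 3-(1,3-dioxolan-2-yl)-6-fluoro-2-methoxybenzoate | COc1c(C(=O)[O-])c(F)ccc1C1OCCO1.[Li+] | intermediate (not isolated)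
12 | 6-fluoro-3-formyl-2-methoxybenzoic acid | COc1c(C=O)ccc(F)c1C(=O)O | intermediate
13 | benzyl 6-fluoro-3-formyl-2-methoxybenzoate | COc1c(C=O)ccc(F)c1C(=O)OCc1ccccc1 | intermediate
14 | benzyl 6-[2-(benzyloxy)-6-({[tert-butyl(dimethyl)silyl]oxy}methyl)-4-methylphenoxy]-3-formyl-2-methoxybenzoate | COc1c(C=O)ccc(Oc2c(OCc3ccccc3)cc(C)cc2CO[Si](C)(C)C(C)(C)C)c1C(=O)OCc1ccccc1 | intermediate
15 | O‑bis(isopinocampheyl)boryl derivative of 16 (borinate from dIpc2B‑methallyl, carbinol carbon S) | COc1c([C@@H](OB([C@@H]2C[C@@H]3C[C@H]([C@H]2C)C3(C)C)[C@@H]2C[C@@H]3C[C@H]([C@H]2C)C3(C)C)CC(C)=C)ccc(Oc2c(OCc3ccccc3)cc(C)cc2CO[Si](C)(C)C(C)(C)C)c1C(=O)OCc1ccccc1 | intermediate (not isolated)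
16 | benzyl 6-[2-(benzyloxy)-6-({[tert-butyl(dimethyl)silyl]oxy}methyl)-4-methylphenoxy]-3-[(1S)-1-hydroxy-3-methylbut-3-en-1-yl]-2-methoxybenzoate | COc1c([C@@H](O)CC(C)=C)ccc(Oc2c(OCc3ccccc3)cc(C)cc2CO[Si](C)(C)C(C)(C)C)c1C(=O)OCc1ccccc1 | intermediate
17 | benzyl 6-[2-(benzyloxy)-6-(hydroxymethyl)-4-methylphenoxy]-3-[(1S)-1-hydroxy-3-methylbut-3-en-1-yl]-2-methoxybenzoate | COc1c([C@@H](O)CC(C)=C)ccc(Oc2c(OCc3ccccc3)cc(C)cc2CO)c1C(=O)OCc1ccccc1 | intermediate
18 | 6-[2-hydroxy-6-(hydroxymethyl)-4-methylphenoxy]-3-[(1S)-1-hydroxy-3-methylbutyl]-2-methoxybenzoic acid | COc1c([C@@H](O)CC(C)C)ccc(Oc2c(O)cc(C)cc2CO)c1C(=O)O | target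

**Totals**
Total steps: 11. Longest linear sequence: 8 steps (1 → 3 → 5 → 6 → 7 → 14 → 16 → 17 → 18); the ring A branch (8 → 13) is 3 steps.

**Three steps most likely to fail**

Step 2 (O‑3‑selective monobenzylation). If the dianion gives mixtures of regioisomers or dibenzylation, the fallback sets out from 3 and comes back at 5. Both phenols of 3 are benzylated (BnBr 2.5 equiv, K2CO3, DMF, 60 °C) to give 2,3-bis(benzyloxy)-5-methylbenzaldehyde F1. Only the benzyl ether ortho to the aldehyde is then removed by chelation‑assisted cleavage with MgBr2·OEt2 (toluene/Et2O, reflux), which returns 5.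

Step 9 (asymmetric methallylation of the ortho‑substituted aldehyde; risk of insufficient ee). The fallback sets out from 14 and comes back at 16. A zinc Barbier methallylation (3‑bromo‑2‑methylpropene, Zn, THF/aq. NH4Cl) still makes the same C–C bond and gives racemic benzyl 6-[2-(benzyloxy)-6-({[tert-butyl(dimethyl)silyl]oxy}methyl)-4-methylphenoxy]-3-(1-hydroxy-3-methylbut-3-en-1-yl)-2-methoxybenzoate F2. Buffered Dess–Martin oxidation (NaHCO3, CH2Cl2, 0 °C) gives benzyl 6-[2-(benzyloxy)-6-({[tert-butyl(dimethyl)silyl]oxy}methyl)-4-methylphenoxy]-2-methoxy-3-(3-methylbut-3-enoyl)benzoate F3, used crude to avoid conjugation of the alkene. The configuration is then set by CBS reduction ((R)‑Me‑CBS, catecholborane, toluene, −78 °C; aryl as the large group gives the S alcohol, and catecholborane spares the alkene), which returns 16.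

Step 11 (hydrogenation; risk of benzylic C–O hydrogenolysis or Pd‑induced alkene migration). The fallback sets out from 16 and comes back at 18. The secondary alcohol of 16 is silylated (TBSOTf, 2,6‑lutidine, CH2Cl2, −78 °C) to benzyl 6-[2-(benzyloxy)-6-({[tert-butyl(dimethyl)silyl]oxy}methyl)-4-methylphenoxy]-3-[(1S)-1-{[tert-butyl(dimethyl)silyl]oxy}-3-methylbut-3-en-1-yl]-2-methoxybenzoate F4. Hydrogenation (H2, Pd/C, EtOAc) with both benzylic oxygens masked as silyl ethers gives 6-[2-hydroxy-6-({[tert-butyl(dimethyl)silyl]oxy}methyl)-4-methylphenoxy]-3-[(1S)-1-{[tert-butyl(dimethyl)silyl]oxy}-3-methylbutyl]-2-methoxybenzoic acid F5. Both silyl ethers are then removed with fluoride (TBAF, THF, rt) to give 18.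

**Further compounds**
F1 | step 2 | 2,3-bis(benzyloxy)-5-methylbenzaldehyde | Cc1cc(C=O)c(OCc2ccccc2)c(OCc2ccccc2)c1
F2 | step 9 | racemic benzyl 6-[2-(benzyloxy)-6-({[tert-butyl(dimethyl)silyl]oxy}methyl)-4-methylphenoxy]-3-(1-hydroxy-3-methylbut-3-en-1-yl)-2-methoxybenzoate | COc1c(C(O)CC(C)=C)ccc(Oc2c(OCc3ccccc3)cc(C)cc2CO[Si](C)(C)C(C)(C)C)c1C(=O)OCc1ccccc1
F3 | step 9 | benzyl 6-[2-(benzyloxy)-6-({[tert-butyl(dimethyl)silyl]oxy}methyl)-4-methylphenoxy]-2-methoxy-3-(3-methylbut-3-enoyl)benzoate | COc1c(C(=O)CC(C)=C)ccc(Oc2c(OCc3ccccc3)cc(C)cc2CO[Si](C)(C)C(C)(C)C)c1C(=O)OCc1ccccc1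
F4 | step 11 | benzyl 6-[2-(benzyloxy)-6-({[tert-butyl(dimethyl)silyl]oxy}methyl)-4-methylphenoxy]-3-[(1S)-1-{[tert-butyl(dimethyl)silyl]oxy}-3-methylbut-3-en-1-yl]-2-methoxybenzoate | COc1c([C@@H](O[Si](C)(C)C(C)(C)C)CC(C)=C)ccc(Oc2c(OCc3ccccc3)cc(C)cc2CO[Si](C)(C)C(C)(C)C)c1C(=O)OCc1ccccc1
F5 | step 11 | 6-[2-hydroxy-6-({[tert-butyl(dimethyl)silyl]oxy}methyl)-4-methylphenoxy]-3-[(1S)-1-{[tert-butyl(dimethyl)silyl]oxy}-3-methylbutyl]-2-methoxybenzoic acid | COc1c([C@@H](O[Si](C)(C)C(C)(C)C)CC(C)C)ccc(Oc2c(O)cc(C)cc2CO[Si](C)(C)C(C)(C)C)c1C(=O)O
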